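**Retrosynthetic overview**
1. The strategy rests on one feature of the flavanone. O1, C8a, C4a and C4 (the ring A edge of ring C) are a latent ortho-quinone methide at the aldehyde oxidation level, and C2–C3 with ring B is a para-methoxystyrene. Ring C is therefore cut at C3–C4 and O1–C2.
2. Rings A and B are bought. Ring C, the only ring made, is closed in one operation from salicylaldehyde 7, trimethyl orthoformate 11 and styrene 10 under a chiral confined Brønsted acid, giving the 2,4-cis 4-methoxyflavan 14 with C2 as (S).
3. The C4 methyl ether already holds the ketone oxidation level. DDQ/water turns it into C4=O, which erases the C4 stereocentre, and buffered fluoride frees the two phenols last.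
4. The C8 side chain travels as allyl. A prenyl group beside the free phenol would cyclise in acid, compete with the styrene as nucleophile, and be oxidised by DDQ at its doubly activated CH2. Cross-metathesis completes the prenyl group at the ketone stage.
5. The allyl group is delivered by Claisen rearrangement from the oxygen that becomes O1, after the other ortho hydroxyl has been silylated. The 8-substitution pattern is thus fixed by connectivity and not by a selective protection.

Key step: step 7

Assumption: the sense of induction of the confined acid cannot be predicted with certainty; its two enantiomers are equally accessible, and the one that gives the (2S,4S)-series is meant.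

**Step 1**
Reactants: 1 2,4,6-trihydroxybenzaldehyde
Product: 2 2,6-dihydroxy-4-methoxybenzaldehyde
Conditions: Me2SO4 (1.0 equiv), K2CO3 (1.0 equiv), acetone, rt
Reagents that add atoms: dimethyl sulfate, COS(=O)(=O)OC
Why: Williamson-type O-methylation that should be regioselective because the para hydroxyl is the most acidic and the only one not held in a hydrogen bond to the formyl oxygen, while the hard sulfate electrophile and a weak base in acetone favour O- over C-alkylation of the phloroglucinol ring.

**Step 2**
Reactants: 2 2,6-dihydroxy-4-methoxybenzaldehyde; 3 allyl bromide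
Product: 4 2-(allyloxy)-6-hydroxy-4-methoxybenzaldehyde
Conditions: 3 (1.05 equiv), K2CO3 (1.1 equiv), acetone, reflux
Reagents that add atoms: none
Why: Williamson etherification in which the two hydroxyls of 2 are equivalent by symmetry, so only one monoether exists, and the second alkylation is slow because the remaining hydroxyl is locked in a chelate with the formyl group.

**Step 3**
Reactants: 4 2-(allyloxy)-6-hydroxy-4-methoxybenzaldehyde
Product: 5 2-(allyloxy)-6-(tert-butyldimethylsilyloxy)-4-methoxybenzaldehyde
Conditions: TBSCl (1.3 equiv), imidazole (2.5 equiv), DMAP (cat.), DMF, rt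
Reagents that add atoms: tert-butyldimethylsilyl chloride, CC(C)(C)[Si](C)(C)Cl
Why: Standard imidazole-promoted silylation of a phenol, applied here to the only free hydroxyl, which fixes this oxygen as the future C5 oxygen before the allyl group is moved.

**Step 4**
Reactants: 5 2-(allyloxy)-6-(tert-butyldimethylsilyloxy)-4-methoxybenzaldehyde
Product: 7 3-allyl-6-(tert-butyldimethylsilyloxy)-2-hydroxy-4-methoxybenzaldehyde, via Claisen dienone 6 (not isolated)
Conditions: N,N-diethylaniline, 190 °C, argon, sealed tube
Reagents that add atoms: none
Why: Aromatic Claisen rearrangement ([3,3]-sigmatropic shift): C3 is the only ortho carbon that bears hydrogen, so dienone 6 formed there tautomerises irreversibly to the phenol, and the oxygen that delivered the allyl group is released as the one free hydroxyl next to it.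

**Step 5**
Reactants: 8 isovanillin (3-hydroxy-4-methoxybenzaldehyde)
Product: 9 3-(tert-butyldimethylsilyloxy)-4-methoxybenzaldehyde
Conditions: TBSCl (1.2 equiv), imidazole (2.0 equiv), CH2Cl2, rt
Reagents that add atoms: tert-butyldimethylsilyl chloride, CC(C)(C)[Si](C)(C)Cl
Why: Standard silylation of the single phenol, which masks the acidic hydroxyl for the ylide step and keeps ring B from acting as an oxygen nucleophile in step 7.

**Step 6**
Reactants: 9 3-(tert-butyldimethylsilyloxy)-4-methoxybenzaldehyde
Product: 10 2-(tert-butyldimethylsilyloxy)-1-methoxy-4-vinylbenzene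
Conditions: Ph3PCH3Br (1.3 equiv), n-BuLi (1.25 equiv), THF, 0 °C; then 9, 0 °C to rt
Reagents that add atoms: methyltriphenylphosphonium bromide, C[P+](c1ccccc1)(c1ccccc1)c1ccccc1.[Br-]
Why: Wittig methylenation of a non-enolisable aromatic aldehyde with the preformed ylide, conditions under which an aryl silyl ether is stable as long as no excess base is present.

**Step 7**
Reactants: 7 3-allyl-6-(tert-butyldimethylsilyloxy)-2-hydroxy-4-methoxybenzaldehyde; 10 2-(tert-butyldimethylsilyloxy)-1-methoxy-4-vinylbenzene; 11 trimethyl orthoformate
Product: 14 (2S,4S)-8-allyl-5-(tert-butyldimethylsilyloxy)-2-[3-(tert-butyldimethylsilyloxy)-4-methoxyphenyl]-4,7-dimethoxychromane, via dimethyl acetal 12 (not isolated), via methoxy ortho-quinone methide 13 (not isolated)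
Conditions: IDPi acid (BINOL-derived imidodiphosphorimidate, 3,3'-Ar = 3,5-(CF3)2C6H3, N-SO2CF3; 5 mol %, enantiomer chosen for (2S,4S)-14), 11 (1.5 equiv), 10 (2 equiv, slow addition), 5 Å molecular sieves, toluene, −30 °C
Reagents that add atoms: none
Why: Proposed new method: acid-catalysed exchange with 11 converts the formyl group of 7 into acetal 12, which ionises with loss of methanol to the methoxy-substituted ortho-quinone methide 13, present as its O-protonated form hydrogen-bonded and ion-paired to the chiral anion. The unsubstituted CH2 terminus of styrene 10 bonds to the exocyclic carbon of 13 (C3–C4) while positive charge develops at the benzylic carbon para to the ring B methoxy group, and the ring A oxygen closes onto that carbon (O1–C2), so ring C is closed by an asynchronous inverse-electron-demand hetero-[4+2] cycloaddition with O1=C8a–C4a=C4 as the heterodiene and C2=C3 as the dienophile. The closest known reaction types are the achiral acid-catalysed coupling of salicylaldehydes, orthoformates and styrenes to 4-alkoxy-2-arylchromans, the chiral-Brønsted-acid-catalysed cycloaddition of ortho-quinone methides with styrenes, and confined-acid cycloadditions of alkoxy-ortho-quinone methides generated from salicylaldehydes and alcohols; their merger into an enantioselective intermolecular three-component reaction has not been shown. C4 is set by the face of 13 that the catalyst pocket leaves open, and C2 is set relative to C4 by the endo orientation of the aryl group, which places 2-aryl and 4-methoxy cis and pseudo-equatorial on the half-chair, so (2S) rests on facial and endo selectivity together. Since a 2,4-trans isomer formed on the same face would carry (2R), it is removed by chromatography at this stage, before C4 is flattened. Regiochemistry follows from the styrene polarity, closure through the correct oxygen is secured because only the allyl-flanked hydroxyl is free, and chemoselectivity is secured by the monosubstituted allyl group, which unlike a prenyl group beside a free phenol is neither protonated by the acid nor a competitor of 10 as π-nucleophile.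

**Step 8**
Reactants: 14 (2S,4S)-8-allyl-5-(tert-butyldimethylsilyloxy)-2-[3-(tert-butyldimethylsilyloxy)-4-methoxyphenyl]-4,7-dimethoxychromane
Product: 16 (2S)-8-allyl-5-(tert-butyldimethylsilyloxy)-2-[3-(tert-butyldimethylsilyloxy)-4-methoxyphenyl]-7-methoxychroman-4-one, via C4 hemiketal 15 (not isolated)
Conditions: DDQ (1.3 equiv), CH2Cl2/aq. NaH2PO4–Na2HPO4 buffer pH 7 (10:1), 0 °C
Reagents that add atoms: water, O
Why: Oxidation of an electron-rich benzylic ether by DDQ, the reaction type behind oxidative cleavage of para-methoxybenzyl ethers: hydride is taken from the pseudo-axial C4–H, the most hydridic position because the cation is stabilised by the α-methoxy group and by the three ortho/para oxygens of ring A, water adds to give hemiketal 15, which loses methanol, and the resulting aryl ketone deactivates ring A so that the monosubstituted allyl CH2 and C2–H (whose configuration is untouched) should be spared.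

**Step 9**
Reactants: 16 (2S)-8-allyl-5-(tert-butyldimethylsilyloxy)-2-[3-(tert-butyldimethylsilyloxy)-4-methoxyphenyl]-7-methoxychroman-4-one; 17 2-methyl-2-butene
Product: 18 (2S)-5-(tert-butyldimethylsilyloxy)-2-[3-(tert-butyldimethylsilyloxy)-4-methoxyphenyl]-7-methoxy-8-(3-methylbut-2-en-1-yl)chroman-4-one
Conditions: second-generation Grubbs catalyst RuCl2(=CHPh)(PCy3)(SIMes) (5 mol %), 17/CH2Cl2 (1:1), 35 °C, sealed flask
Reagents that add atoms: none
Why: Olefin cross-metathesis of a terminal allylarene with an excess of 2-methyl-2-butene, a standard way to turn allyl into prenyl that is driven by loss of propene, is neutral and therefore leaves the C2 stereocentre, the ketone and the silyl ethers alone.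

**Step 10**
Reactants: 18 (2S)-5-(tert-butyldimethylsilyloxy)-2-[3-(tert-butyldimethylsilyloxy)-4-methoxyphenyl]-7-methoxy-8-(3-methylbut-2-en-1-yl)chroman-4-one
Product: 19 (2S)-5-hydroxy-2-(3-hydroxy-4-methoxyphenyl)-7-methoxy-8-(3-methylbut-2-en-1-yl)chroman-4-one (CNP0228678.1)
Conditions: TBAF (2.5 equiv), AcOH (3 equiv), THF, 0 °C
Reagents that add atoms: none
Why: Fluoride-induced cleavage of aryl silyl ethers, buffered by acetic acid so that no free phenoxide or enolate can trigger retro-oxa-Michael opening of ring C to the chalcone, which keeps C2 as (S).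

**Compound list**
1 | 2,4,6-trihydroxybenzaldehyde | O=Cc1c(O)cc(O)cc1O | starting material
2 | 2,6-dihydroxy-4-methoxybenzaldehyde | O=Cc1c(O)cc(OC)cc1O | intermediate
3 | allyl bromide | C=CCBr | starting material
4 | 2-(allyloxy)-6-hydroxy-4-methoxybenzaldehyde | O=Cc1c(O)cc(OC)cc1OCC=C | intermediate
5 | 2-(allyloxy)-6-(tert-butyldimethylsilyloxy)-4-methoxybenzaldehyde | O=Cc1c(OCC=C)cc(OC)cc1O[Si](C)(C)C(C)(C)C | intermediate
6 | 5-allyl-2-(tert-butyldimethylsilyloxy)-4-methoxy-6-oxocyclohexa-1,3-diene-1-carbaldehyde (Claisen dienone, racemic, not isolated) | O=CC1=C(O[Si](C)(C)C(C)(C)C)C=C(OC)C(CC=C)C1=O | intermediate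
7 | 3-allyl-6-(tert-butyldimethylsilyloxy)-2-hydroxy-4-methoxybenzaldehyde | O=Cc1c(O)c(CC=C)c(OC)cc1O[Si](C)(C)C(C)(C)C | intermediate
8 | isovanillin (3-hydroxy-4-methoxybenzaldehyde) | COc1ccc(C=O)cc1O | starting material
9 | 3-(tert-butyldimethylsilyloxy)-4-methoxybenzaldehyde | COc1ccc(C=O)cc1O[Si](C)(C)C(C)(C)C | intermediate
10 | 2-(tert-butyldimethylsilyloxy)-1-methoxy-4-vinylbenzene | C=Cc1ccc(OC)c(O[Si](C)(C)C(C)(C)C)c1 | intermediate
11 | trimethyl orthoformate | COC(OC)OC | starting material
12 | 2-allyl-5-(tert-butyldimethylsilyloxy)-6-(dimethoxymethyl)-3-methoxyphenol (dimethyl acetal of 7, not isolated) | COC(OC)c1c(O)c(CC=C)c(OC)cc1O[Si](C)(C)C(C)(C)C | intermediate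
13 | 2-allyl-5-(tert-butyldimethylsilyloxy)-3-methoxy-6-(methoxymethylidene)cyclohexa-2,4-dien-1-one (exocyclic geometry not defined, not isolated) | COC=C1C(=O)C(CC=C)=C(OC)C=C1O[Si](C)(C)C(C)(C)C | intermediate
14 | (2S,4S)-8-allyl-5-(tert-butyldimethylsilyloxy)-2-[3-(tert-butyldimethylsilyloxy)-4-methoxyphenyl]-4,7-dimethoxychromane (2,4-cis) | COc1ccc([C@@H]2C[C@H](OC)c3c(O[Si](C)(C)C(C)(C)C)cc(OC)c(CC=C)c3O2)cc1O[Si](C)(C)C(C)(C)C | intermediate
15 | (2S)-8-allyl-5-(tert-butyldimethylsilyloxy)-2-[3-(tert-butyldimethylsilyloxy)-4-methoxyphenyl]-4,7-dimethoxychroman-4-ol (hemiketal, C4 not defined, not isolated) | COc1ccc([C@@H]2CC(O)(OC)c3c(O[Si](C)(C)C(C)(C)C)cc(OC)c(CC=C)c3O2)cc1O[Si](C)(C)C(C)(C)C | intermediate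
16 | (2S)-8-allyl-5-(tert-butyldimethylsilyloxy)-2-[3-(tert-butyldimethylsilyloxy)-4-methoxyphenyl]-7-methoxychroman-4-one | COc1ccc([C@@H]2CC(=O)c3c(O[Si](C)(C)C(C)(C)C)cc(OC)c(CC=C)c3O2)cc1O[Si](C)(C)C(C)(C)C | intermediate
17 | 2-methyl-2-butene | CC=C(C)C | starting material
18 | (2S)-5-(tert-butyldimethylsilyloxy)-2-[3-(tert-butyldimethylsilyloxy)-4-methoxyphenyl]-7-methoxy-8-(3-methylbut-2-en-1-yl)chroman-4-one | COc1ccc([C@@H]2CC(=O)c3c(O[Si](C)(C)C(C)(C)C)cc(OC)c(CC=C(C)C)c3O2)cc1O[Si](C)(C)C(C)(C)C | intermediate
19 | (2S)-5-hydroxy-2-(3-hydroxy-4-methoxyphenyl)-7-methoxy-8-(3-methylbut-2-en-1-yl)chroman-4-one (CNP0228678.1) | COc1ccc([C@@H]2CC(=O)c3c(O)cc(OC)c(CC=C(C)C)c3O2)cc1O | target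

**Step count**
Total step count: 10.
Longest linear sequence: 8 steps (steps 1, 2, 3, 4, 7, 8, 9, 10).

**Steps most likely to fail**

**Step 7.**
- The confined pocket may not discriminate the two faces of the ion pair, or the endo and exo approaches, when both partners carry bulky silyl ethers.
- Cationic oligomerisation of the styrene and re-ionisation at C4 may further erode the outcome.
- Acid-induced loss of the ortho silyl group would open a second closure mode through the other oxygen.
- The fallback sets out from 7, 10 and 11 and moves the stereocontrol from the cycloaddition to a late kinetic resolution. The three components are coupled under an achiral acid (Sc(OTf)3 10 mol %, CH2Cl2, 0 °C), the known racemic form of the reaction, to the racemic 2,4-cis 4-methoxyflavan F1. DDQ under the conditions of step 8 gives the racemic 8-allylflavanone bis-silyl ether F2. Asymmetric transfer hydrogenation with RuCl[(R,R)-TsDPEN](p-cymene) and HCO2H/Et3N, an established kinetic resolution of racemic flavanones, is stopped near half conversion. It should reduce the (2R)-enantiomer to the (2R,4R)-cis-flavan-4-ol F3, which is separated by chromatography from the unreacted (2S)-ketone. The route is rejoined at 16.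

**Step 8.**
- Hydride abstraction may compete at the allylic-benzylic CH2 on C8.
- It may also compete at C2–H, which would open ring C and destroy the stereocentre.
- The fallback sets out from 14 and replaces hydride abstraction by ionic exchange followed by alcohol oxidation. Solvolysis with PPTS in acetone/water at rt should ionise only at C4, whose cation is stabilised by the three ring A oxygens, and gives the (2S)-flavan-4-ol F4 as both C4 epimers. Dess–Martin periodinane with NaHCO3 in CH2Cl2, which tolerates the allyl group, oxidises both epimers to the same ketone. The route is rejoined at 16.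

**Step 4.**
- At 190 °C the silyl ether may be lost or transferred between the oxygens.
- The allyl group may migrate onward to the para position by way of the formyl-bearing ortho carbon.
- The crowded aldehyde may decompose.
- The fallback sets out from 4 and reverses the order of events. The unsilylated ether is rearranged (N,N-diethylaniline, 180 °C), its aldehyde stabilised by the chelated hydroxyl, to 3-allyl-2,6-dihydroxy-4-methoxybenzaldehyde F5. The two hydroxyls are then told apart by steric demand: one equivalent of TBSCl with imidazole in CH2Cl2 at 0 °C should silylate the hydroxyl flanked by H-5 rather than the one crowded by the allyl group. The constitution is to be confirmed by an NOE contact between the silyl methyl groups and H-5. The route is rejoined at 7.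

**Further compounds**
F1 | step 7 | racemic (2S*,4S*)-8-allyl-5-(tert-butyldimethylsilyloxy)-2-[3-(tert-butyldimethylsilyloxy)-4-methoxyphenyl]-4,7-dimethoxychromane (both enantiomers) | COc1ccc([C@@H]2C[C@H](OC)c3c(O[Si](C)(C)C(C)(C)C)cc(OC)c(CC=C)c3O2)cc1O[Si](C)(C)C(C)(C)C.COc1ccc([C@H]2C[C@@H](OC)c3c(O[Si](C)(C)C(C)(C)C)cc(OC)c(CC=C)c3O2)cc1O[Si](C)(C)C(C)(C)C
F2 | step 7 | racemic 8-allyl-5-(tert-butyldimethylsilyloxy)-2-[3-(tert-butyldimethylsilyloxy)-4-methoxyphenyl]-7-methoxychroman-4-one (both enantiomers) | COc1ccc([C@@H]2CC(=O)c3c(O[Si](C)(C)C(C)(C)C)cc(OC)c(CC=C)c3O2)cc1O[Si](C)(C)C(C)(C)C.COc1ccc([C@H]2CC(=O)c3c(O[Si](C)(C)C(C)(C)C)cc(OC)c(CC=C)c3O2)cc1O[Si](C)(C)C(C)(C)C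
F3 | step 7 | (2R,4R)-8-allyl-5-(tert-butyldimethylsilyloxy)-2-[3-(tert-butyldimethylsilyloxy)-4-methoxyphenyl]-7-methoxychroman-4-ol | COc1ccc([C@H]2C[C@@H](O)c3c(O[Si](C)(C)C(C)(C)C)cc(OC)c(CC=C)c3O2)cc1O[Si](C)(C)C(C)(C)C
F4 | step 8 | (2S)-8-allyl-5-(tert-butyldimethylsilyloxy)-2-[3-(tert-butyldimethylsilyloxy)-4-methoxyphenyl]-7-methoxychroman-4-ol (both C4 epimers) | COc1ccc([C@@H]2CC(O)c3c(O[Si](C)(C)C(C)(C)C)cc(OC)c(CC=C)c3O2)cc1O[Si](C)(C)C(C)(C)C
F5 | step 4 | 3-allyl-2,6-dihydroxy-4-methoxybenzaldehyde | O=Cc1c(O)c(CC=C)c(OC)cc1O
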